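Assumption: the target has no stereocentre and no stereogenic double bond (the prenyl alkene carries two methyl groups), so it is achiral and there is no enantiomer to control; indole-3-pyruvic acid is taken as a commercial keto acid.

**Retrosynthetic overview**
- Target ⇒ asterriquinone D (the 2,5-dimethoxy-3,6-di(indol-3-yl)benzoquinone) + a prenylstannane: one vinylogous-ester OMe is exchanged for prenyl, the chemical counterpart of the biosynthetic hydroxyl-to-prenyl exchange on the quinone core.
- Asterriquinone D ⇒ two molecules of methyl indole-3-pyruvate: head-to-tail double Claisen (Claisen, then Dieckmann), the same C3-to-C1 dimerisation by which the bis-indolylquinone synthetases build the ring from tryptophan-derived indolepyruvate; the dianion is O-methylated in the same flask.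
- Methyl indole-3-pyruvate ⇒ indole-3-pyruvic acid + MeI.
- Ring order: both indole rings are bought; the quinone ring is the only ring made (step 2). Three steps, no protecting groups.

**Route**

Step 1
Reactants: 1 indole-3-pyruvic acid; 2 iodomethane
Product: 3 methyl 3-(1H-indol-3-yl)-2-oxopropanoate (methyl indole-3-pyruvate; keto form drawn, mainly the enol in solution)
Conditions: KHCO3 (1.2 equiv), MeI (1.5 equiv), DMF, rt, Ar, dark
Reagents that add atoms: iodomethane, CI
Why: SN2 O-alkylation of the carboxylate; KHCO3 ionises only the carboxylic acid (not the enol OH or the indole N–H), so MeI gives the methyl ester, as in the usual esterification of arylpyruvic acids; no stereocentre.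

Step 2
Reactants: 3 methyl 3-(1H-indol-3-yl)-2-oxopropanoate (two molecules); 4 dimethyl sulfate
Product: 7 asterriquinone D = 2,5-di(1H-indol-3-yl)-3,6-dimethoxycyclohexa-2,5-diene-1,4-dione, via triketo ester 5 (not isolated), via disodium quinonate 6 (not isolated)
Conditions: NaOMe (1.0 equiv per 3), MeOH–toluene, reflux with removal of MeOH, Ar; then DMF, Me2SO4 (1.3 equiv per 3), 45 °C
Reagents that add atoms: dimethyl sulfate, COS(=O)(=O)OC
Why: Proposed new method: head-to-tail double Claisen condensation – the C3 enolate of one keto ester acylates the ester carbonyl of the second (giving 5) and the mirror-image Dieckmann closure forms the six-membered ring, which gives the tetraketone tautomer of the dihydroxyquinone with no redox change, as in the thioesterase-domain dimerisation of indolepyruvate in the terrequinone/asterriquinone pathway; the closest known reaction is the Fichter synthesis of 2,5-dialkyl-3,6-dihydroxybenzoquinones from aliphatic α-keto esters and sodium alkoxide; the competing aldol additions to the keto group are reversible under methoxide at reflux, whereas 6, a doubly vinylogous carboxylate that precipitates, is the thermodynamic sink, and its oxygens (the only anionic sites; the indole N–H stays un-ionised) are then O-methylated by dimethyl sulfate as in the standard etherification of polyporic-acid-type hydroxyquinones; no stereocentre is formed.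

Step 3
Reactants: 7 asterriquinone D; 8 tributyl(3-methylbut-2-en-1-yl)stannane
Product: 11 target = 2,5-di(1H-indol-3-yl)-3-methoxy-6-(3-methylbut-2-en-1-yl)cyclohexa-2,5-diene-1,4-dione, via quinol adduct 9 (not isolated), via rearranged enol 10 (not isolated)
Conditions: prenylSnBu3 (1.1 equiv), BF3·OEt2 (2.2 equiv), CH2Cl2, −78 → −20 °C; H2O
Reagents that add atoms: tributyl(3-methylbut-2-en-1-yl)stannane, CCCC[Sn](CCCC)(CCCC)CC=C(C)C
Why: Proposed new method: BF3 activates a quinone carbonyl, the stannane attacks it through its γ-carbon (SE2′, as in the Naruta allylstannane prenylation of methoxyquinones) to give quinol 9, and the ensuing [3,3] shift moves the allyl unit to the ring carbon next to the other carbonyl with a second allylic inversion (normal prenyl); only the shift onto the methoxy-bearing carbon (10) can be followed by vinylogous β-elimination of methanol, which restores the quinone and drains the reversible alternatives, so the net result is ipso replacement of one vinylogous-ester methoxy group by prenyl at the quinone oxidation level (closest known types: Lewis-acid allylstannane–quinone allylation and addition–elimination at vinylogous esters); about one equivalent of stannane at low temperature limits the reaction to mono-substitution, and no stereocentre survives (9 and 10 are racemic transients).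

**Compound list**

1 | indole-3-pyruvic acid, 3-(1H-indol-3-yl)-2-oxopropanoic acid | OC(=O)C(=O)Cc1c[nH]c2ccccc12 | starting material
2 | iodomethane | CI | starting material
3 | methyl 3-(1H-indol-3-yl)-2-oxopropanoate (keto form; achiral) | COC(=O)C(=O)Cc1c[nH]c2ccccc12 | intermediate
4 | dimethyl sulfate | COS(=O)(=O)OC | starting material
5 | methyl 3,6-di(1H-indol-3-yl)-2,4,5-trioxohexanoate (racemic, present as its sodium enolate) | COC(=O)C(=O)C(c1c[nH]c2ccccc12)C(=O)C(=O)Cc1c[nH]c2ccccc12 | intermediate
6 | disodium 2,5-di(1H-indol-3-yl)-3,6-dioxocyclohexa-1,4-diene-1,4-bis(olate), the disodium salt of didemethylasterriquinone D | [Na+].[Na+].[O-]C1=C(c2c[nH]c3ccccc23)C(=O)C([O-])=C(c2c[nH]c3ccccc23)C1=O | intermediate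
7 | asterriquinone D, 2,5-di(1H-indol-3-yl)-3,6-dimethoxycyclohexa-2,5-diene-1,4-dione (achiral) | COC1=C(c2c[nH]c3ccccc23)C(=O)C(OC)=C(c2c[nH]c3ccccc23)C1=O | intermediate
8 | tributyl(3-methylbut-2-en-1-yl)stannane (prenyltributylstannane) | CCCC[Sn](CCCC)(CCCC)CC=C(C)C | starting material
9 | 4-hydroxy-3,6-di(1H-indol-3-yl)-2,5-dimethoxy-4-(2-methylbut-3-en-2-yl)cyclohexa-2,5-dien-1-one (racemic; boron-bound in the flask, free alcohol drawn) | OC1(C(C)(C)C=C)C(OC)=C(c2c[nH]c3ccccc23)C(=O)C(OC)=C1c1c[nH]c2ccccc12 | intermediate
10 | 4-hydroxy-2,5-di(1H-indol-3-yl)-3,6-dimethoxy-6-(3-methylbut-2-en-1-yl)cyclohexa-2,4-dien-1-one (racemic; boron-bound in the flask, free enol drawn) | OC1=C(c2c[nH]c3ccccc23)C(OC)(CC=C(C)C)C(=O)C(c2c[nH]c3ccccc23)=C1OC | intermediate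
11 | 2,5-di(1H-indol-3-yl)-3-methoxy-6-(3-methylbut-2-en-1-yl)cyclohexa-2,5-diene-1,4-dione (CNP0506434.0; achiral) | COC1=C(c2c[nH]c3ccccc23)C(=O)C(CC=C(C)C)=C(c2c[nH]c3ccccc23)C1=O | target

**Step count and risks**

Total step count: 3. Longest linear sequence: 3 steps (1 → 3 → 7 → 11).

Steps most likely to fail, in decreasing order of risk:

Step 2 (ring formation). The kinetically easier aldol addition to the keto group, followed by lactonisation to a butenolide dimer, may trap the material. The enolised ester is also a weak acyl acceptor, and alkylation of 6 may give some ortho-quinone ether. Fallback, setting out from 1 and coming back at 7: the ring formation is given to the enzyme that performs it in nature. The holo form of the adenylation–thiolation–thioesterase synthetase TdiA (recombinant, phosphopantetheinylated; ATP, MgCl2, pH 7.5 buffer, 25 °C, or a whole-cell expression host fed with 1) loads 1 as a thioester and dimerises it to didemethylasterriquinone D F1. This is extracted after acidification and O-methylated with TMSCHN2 (MeOH/toluene, 0 °C) to give 7.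

Step 3 (methoxy-to-prenyl exchange). The allyl shift may go to the indolyl-bearing carbon (a dead-end adduct). Direct conjugate attack would give the reverse-prenyl isomer, and a second substitution is possible. Fallback, setting out from 7 and coming back at 11: the addition–elimination is replaced by a cross-coupling. One vinylogous ester of 7 is hydrolysed (NaOH 1.1 equiv, aqueous THF/MeOH, rt, then dilute HCl; the hydroxyquinone anion formed shields the second methoxy group) to 2-hydroxy-3,6-di(1H-indol-3-yl)-5-methoxycyclohexa-2,5-diene-1,4-dione F2. Treatment with PhNTf2/Et3N (CH2Cl2, 0 °C) gives the vinylogous acyl triflate 2,5-di(1H-indol-3-yl)-4-methoxy-3,6-dioxocyclohexa-1,4-dien-1-yl trifluoromethanesulfonate F3. Stille coupling of F3 with 8 (Pd(PPh3)4 5 mol %, LiCl, dioxane, 90 °C) then gives 11.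

Step 1 (esterification). The keto acid is prone to air oxidation once ionised, and some enol O-methylation is possible. Fallback, setting out from 1 and coming back at 3: base and alkylating agent are avoided altogether. 1 is heated with HC(OMe)3/MeOH and catalytic TsOH (Fischer esterification with simultaneous ketalisation of the keto group) to give methyl 3-(1H-indol-3-yl)-2,2-dimethoxypropanoate F4. Brief treatment with aqueous TFA in acetone at 0 °C removes the ketal and returns 3.

Further compounds
F1 | step 2 | didemethylasterriquinone D, 2,5-dihydroxy-3,6-di(1H-indol-3-yl)cyclohexa-2,5-diene-1,4-dione | OC1=C(c2c[nH]c3ccccc23)C(=O)C(O)=C(c2c[nH]c3ccccc23)C1=O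
F2 | step 3 | 2-hydroxy-3,6-di(1H-indol-3-yl)-5-methoxycyclohexa-2,5-diene-1,4-dione | COC1=C(c2c[nH]c3ccccc23)C(=O)C(O)=C(c2c[nH]c3ccccc23)C1=O
F3 | step 3 | 2,5-di(1H-indol-3-yl)-4-methoxy-3,6-dioxocyclohexa-1,4-dien-1-yl trifluoromethanesulfonate | COC1=C(c2c[nH]c3ccccc23)C(=O)C(OS(=O)(=O)C(F)(F)F)=C(c2c[nH]c3ccccc23)C1=O
F4 | step 1 | methyl 3-(1H-indol-3-yl)-2,2-dimethoxypropanoate | COC(=O)C(OC)(OC)Cc1c[nH]c2ccccc12
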